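**Retrosynthetic overview**

1. C1 acid from a primary alcohol; the C5–CH3 bond from opening a bridged peroxyketal (2,6,7-trioxabicyclo[3.2.1]octane) with AlMe3, the C3 arm delivering methyl to its own face.
2. Peroxyketal from a β-oxetanyl ketone and H2O2: 5-exo opening of the oxetane at C3 with inversion closes the 1,2-dioxolane, and the freed C1 hydroxyl closes the ketal.
3. C10=C11 by Julia–Kocienski olefination of the aldehyde obtained by ozonolysis of a terpene alkene; C7 comes from the chiral pool.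
4. Key bond C4–C5: dithiane acyl anion of the terpene aldehyde plus an enantiopure 2-methylglycidyl sulfonate (two natively electrophilic carbons), telescoped with epoxide transposition and ylide ring expansion to the oxetane; C3 comes from the glycidyl unit.
5. Ring order: dithiane (temporary), oxirane, oxetane, then 1,2-dioxolane and six-membered ketal ring together; the ketal ring is opened last and the dioxolane stays.

Assumption: the (E)-styrenyl pentenol and the enantiopure 2-methylglycidyl sulfonate used as starting materials are bought as such; locants C1–C15 are those of the target chain (C1 = CO2H).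

**Route**

Step 1
Reactants: 1 (4E)-5-phenylpent-4-en-1-ol
Product: 2 1-phenyl-5-{[(4E)-5-phenylpent-4-en-1-yl]sulfanyl}-1H-tetrazole
Conditions: 1-phenyl-1H-tetrazole-5-thiol, PPh3, DIAD, THF, 0 → 23 °C
Reagents that add atoms: 1-phenyl-1H-tetrazole-5-thiol, Sc1nnnn1-c1ccccc1
Why: Mitsunobu thioetherification of an unhindered primary alcohol with the acidic tetrazole thiol; no stereocentre is involved and the styrenyl alkene is untouched.

Step 2
Reactants: 2 1-phenyl-5-{[(4E)-5-phenylpent-4-en-1-yl]sulfanyl}-1H-tetrazole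
Product: 4 1-phenyl-5-{[(4E)-5-phenylpent-4-en-1-yl]sulfonyl}-1H-tetrazole, via sulfoxide 3 (not isolated)
Conditions: (NH4)6Mo7O24·4H2O (cat.), 30% aq. H2O2, EtOH, 0 → 23 °C
Reagents that add atoms: hydrogen peroxide, OO
Why: Molybdate-catalysed sulfide-to-sulfone oxidation, which is much faster at sulfur than epoxidation of the conjugated alkene.

Step 3
Reactants: 5 (3R)-3,7-dimethyloct-6-enal ((R)-citronellal)
Product: 6 2-[(2R)-2,6-dimethylhept-5-en-1-yl]-1,3-dithiane
Conditions: HS(CH2)3SH, BF3·OEt2 (cat.), CH2Cl2, −20 °C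
Reagents that add atoms: propane-1,3-dithiol, SCCCS
Why: Lewis-acid dithioacetalisation turns the aldehyde carbon (C5) into a latent acyl anion (Corey–Seebach umpolung); excess dithiol and low temperature outrun the carbonyl-ene cyclisation, and the remote C7 stereocentre from the chiral pool is untouched.

Step 4
Reactants: 6 2-[(2R)-2,6-dimethylhept-5-en-1-yl]-1,3-dithiane and 7 [(2R)-2-methyloxiran-2-yl]methyl 4-methylbenzenesulfonate ((R)-2-methylglycidyl tosylate)
Product: 12 2-[(2R)-2,6-dimethylhept-5-en-1-yl]-2-{[(2S)-2-methyloxetan-2-yl]methyl}-1,3-dithiane, via lithiated dithiane 8 (not isolated), via tosyloxy alkoxide 9 (not isolated), via epoxide 10 (not isolated), via sulfoxonium betaine 11 (not isolated)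
Conditions: n-BuLi, THF, −20 °C; DMPU, then 7, −78 → 23 °C; then Me3S(O)I, KOtBu, t-BuOH, 55 °C
Reagents that add atoms: trimethylsulfoxonium iodide, C[S+](C)(C)=O.[I-]
Why: Corey–Seebach acyl-anion alkylation joins two natively electrophilic carbons: the C5 carbanion opens the oxirane of 7 at its CH2 (C4; the neopentyl CH2OTs cannot compete), the tertiary alkoxide displaces tosylate to transpose the epoxide (as with epichlorohydrin), and Corey–Chaykovsky-type ring expansion by dimethylsulfoxonium methylide at the new epoxide CH2 gives the oxetane; no bond to C3 is broken, so its configuration comes unchanged from 7 (only the CIP label changes).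

Step 5
Reactants: 12 2-[(2R)-2,6-dimethylhept-5-en-1-yl]-2-{[(2S)-2-methyloxetan-2-yl]methyl}-1,3-dithiane
Product: 13 (4R)-4,8-dimethyl-1-[(2S)-2-methyloxetan-2-yl]non-7-en-2-one
Conditions: MeI, CaCO3, MeCN/H2O (4:1), 45 °C
Reagents that add atoms: water, O
Why: Alkylative dithiane hydrolysis (S-methylation, then water) unmasks the C5 ketone under buffered, near-neutral conditions that spare the oxetane and the trisubstituted alkene; no stereocentre is touched.

Step 6
Reactants: 13 (4R)-4,8-dimethyl-1-[(2S)-2-methyloxetan-2-yl]non-7-en-2-one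
Product: 15 (4R)-4-methyl-7-[(2S)-2-methyloxetan-2-yl]-6-oxoheptanal, via ozonide 14 (not isolated)
Conditions: O3, CH2Cl2, −78 °C; then PPh3, −78 → 23 °C
Reagents that add atoms: ozone, [O-][O+]=O
Why: Ozonolysis with reductive work-up cleaves the only alkene to the C10 aldehyde (acetone is lost); ketone, oxetane and both stereocentres are inert.

Step 7
Reactants: 15 (4R)-4-methyl-7-[(2S)-2-methyloxetan-2-yl]-6-oxoheptanal and 4 1-phenyl-5-{[(4E)-5-phenylpent-4-en-1-yl]sulfonyl}-1H-tetrazole
Product: 17 (4R,7E,11E)-4-methyl-1-[(2S)-2-methyloxetan-2-yl]-12-phenyldodeca-7,11-dien-2-one, via potassium sulfonyl carbanion 16 (not isolated)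
Conditions: 4, KN(SiMe3)2, DME, −60 °C; then 15, −60 → 23 °C
Reagents that add atoms: none
Why: Julia–Kocienski olefination: the pre-formed sulfonyl carbanion adds to the aldehyde far faster than it adds to or enolises the ketone, and Smiles rearrangement with anti elimination gives the E C10=C11 alkene (potassium base in DME).

Step 8
Reactants: 17 (4R,7E,11E)-4-methyl-1-[(2S)-2-methyloxetan-2-yl]-12-phenyldodeca-7,11-dien-2-one
Product: 20 (1R,5R)-5-methyl-1-[(2R,5E,9E)-2-methyl-10-phenyldeca-5,9-dien-1-yl]-2,6,7-trioxabicyclo[3.2.1]octane, via ketone perhydrate 18 (not isolated), via dioxolanol 19 (not isolated)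
Conditions: H2O2 (anhydrous, in Et2O, 10 equiv), Me3SiOTf (0.2 equiv), Et2O, −78 → 0 °C; then camphorsulfonic acid (cat.), 4 Å molecular sieves, CH2Cl2, 23 °C
Reagents that add atoms: hydrogen peroxide, OO
Why: Proposed new method: under Lewis acid the ketone equilibrates with its perhydrate, whose OOH attacks the activated oxetane at the tertiary carbon C3 in a 5-exo SN2-like opening with inversion (setting C3), and the C1 hydroxyl thus released closes the six-membered ketal, the bridge fixing the ketal carbon; the closest known reactions are the stereospecific Lewis-acid opening of 2,2-disubstituted oxetanes by H2O2 or by an internal hydroperoxide (giving 3-hydroperoxyalkanols and 1,2-dioxolanes) and acid-catalysed formation of 3-alkoxy-1,2-dioxolanes from β-hydroperoxy ketones.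

Step 9
Reactants: 20 (1R,5R)-5-methyl-1-[(2R,5E,9E)-2-methyl-10-phenyldeca-5,9-dien-1-yl]-2,6,7-trioxabicyclo[3.2.1]octane
Product: 22 2-[(3R,5R)-3,5-dimethyl-5-[(2R,5E,9E)-2-methyl-10-phenyldeca-5,9-dien-1-yl]-1,2-dioxolan-3-yl]ethan-1-ol, via aluminium alkoxide 21 (not isolated)
Conditions: AlMe3 (3 equiv), CH2Cl2, −78 → −20 °C; then aq. potassium sodium tartrate (KNaC4H4O6)
Reagents that add atoms: trimethylaluminium, C[Al](C)C
Why: Proposed new method: AlMe3 binds the more basic ether oxygen of the peroxyketal, ionises the C5–O bond to a peroxycarbenium ion paired with the alkoxyaluminate that the two-carbon arm holds on its own face, and transfers methyl to that face (retention), so the C5 methyl ends cis to the C3 arm as in the target; the closest known reactions are retentive organoaluminium cleavage of acetals and anhydro sugars and Lewis-acid-mediated C–C bond formation at 3-alkoxy-1,2-dioxolanes through peroxycarbenium ions.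

Step 10
Reactants: 22 2-[(3R,5R)-3,5-dimethyl-5-[(2R,5E,9E)-2-methyl-10-phenyldeca-5,9-dien-1-yl]-1,2-dioxolan-3-yl]ethan-1-ol
Product: 24 2-[(3S,5R)-3,5-dimethyl-5-[(2R,5E,9E)-2-methyl-10-phenyldeca-5,9-dien-1-yl]-1,2-dioxolan-3-yl]acetic acid, via aldehyde 23 (not isolated)
Conditions: TEMPO (0.2 equiv), PhI(OAc)2 (2.5 equiv), MeCN/H2O (1:1), 23 °C
Reagents that add atoms: water, O
Why: TEMPO/PhI(OAc)2 oxidation in wet acetonitrile takes the primary alcohol through the aldehyde hydrate to the acid; the oxoammonium oxidant leaves the dialkyl peroxide, both alkenes and all three stereocentres alone.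

**Compound list**

1 | (4E)-5-phenylpent-4-en-1-ol | OCCC/C=C/c1ccccc1 | starting material
2 | 1-phenyl-5-{[(4E)-5-phenylpent-4-en-1-yl]sulfanyl}-1H-tetrazole | c1ccccc1/C=C/CCCSc1nnnn1-c1ccccc1 | intermediate
3 | 1-phenyl-5-{[(4E)-5-phenylpent-4-en-1-yl]sulfinyl}-1H-tetrazole (racemic at sulfur, not isolated) | c1ccccc1/C=C/CCCS(=O)c1nnnn1-c1ccccc1 | intermediate
4 | 1-phenyl-5-{[(4E)-5-phenylpent-4-en-1-yl]sulfonyl}-1H-tetrazole | c1ccccc1/C=C/CCCS(=O)(=O)c1nnnn1-c1ccccc1 | intermediate
5 | (3R)-3,7-dimethyloct-6-enal, (R)-citronellal | C[C@H](CCC=C(C)C)CC=O | starting material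
6 | 2-[(2R)-2,6-dimethylhept-5-en-1-yl]-1,3-dithiane | C[C@H](CCC=C(C)C)CC1SCCCS1 | intermediate
7 | [(2R)-2-methyloxiran-2-yl]methyl 4-methylbenzenesulfonate, (R)-2-methylglycidyl tosylate | Cc1ccc(cc1)S(=O)(=O)OC[C@@]1(C)CO1 | starting material
8 | {2-[(2R)-2,6-dimethylhept-5-en-1-yl]-1,3-dithian-2-yl}lithium (not isolated) | C[C@H](CCC=C(C)C)CC1([Li])SCCCS1 | intermediate
9 | lithium (2R)-1-{2-[(2R)-2,6-dimethylhept-5-en-1-yl]-1,3-dithian-2-yl}-2-methyl-3-(tosyloxy)propan-2-olate (not isolated) | C[C@H](CCC=C(C)C)CC1(C[C@@](C)(O[Li])COS(=O)(=O)c2ccc(C)cc2)SCCCS1 | intermediate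
10 | 2-[(2R)-2,6-dimethylhept-5-en-1-yl]-2-{[(2R)-2-methyloxiran-2-yl]methyl}-1,3-dithiane (not isolated) | C[C@H](CCC=C(C)C)CC1(C[C@]2(C)CO2)SCCCS1 | intermediate
11 | (2S)-1-{2-[(2R)-2,6-dimethylhept-5-en-1-yl]-1,3-dithian-2-yl}-4-[dimethyl(oxo)sulfonio]-2-methylbutan-2-olate (betaine, not isolated) | C[C@H](CCC=C(C)C)CC1(C[C@@](C)([O-])CC[S+](C)(C)=O)SCCCS1 | intermediate
12 | 2-[(2R)-2,6-dimethylhept-5-en-1-yl]-2-{[(2S)-2-methyloxetan-2-yl]methyl}-1,3-dithiane | C[C@H](CCC=C(C)C)CC1(C[C@]2(C)CCO2)SCCCS1 | intermediate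
13 | (4R)-4,8-dimethyl-1-[(2S)-2-methyloxetan-2-yl]non-7-en-2-one | C[C@H](CCC=C(C)C)CC(=O)C[C@]1(C)CCO1 | intermediate
14 | (4R)-6-(5,5-dimethyl-1,2,4-trioxolan-3-yl)-4-methyl-1-[(2S)-2-methyloxetan-2-yl]hexan-2-one (ozonide, epimers at the trioxolane CH, not isolated) | C[C@H](CCC1OOC(C)(C)O1)CC(=O)C[C@]1(C)CCO1 | intermediate
15 | (4R)-4-methyl-7-[(2S)-2-methyloxetan-2-yl]-6-oxoheptanal | C[C@H](CCC=O)CC(=O)C[C@]1(C)CCO1 | intermediate
16 | potassium salt of the α-sulfonyl carbanion of 4 (not isolated) | [K+].c1ccccc1/C=C/CC[CH-]S(=O)(=O)c1nnnn1-c1ccccc1 | intermediate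
17 | (4R,7E,11E)-4-methyl-1-[(2S)-2-methyloxetan-2-yl]-12-phenyldodeca-7,11-dien-2-one | C[C@H](CC/C=C/CC/C=C/c1ccccc1)CC(=O)C[C@]1(C)CCO1 | intermediate
18 | (4R,7E,11E)-2-hydroperoxy-4-methyl-1-[(2S)-2-methyloxetan-2-yl]-12-phenyldodeca-7,11-dien-2-ol (ketone perhydrate, C2 epimers, not isolated) | C[C@H](CC/C=C/CC/C=C/c1ccccc1)CC(O)(OO)C[C@]1(C)CCO1 | intermediate
19 | (5R)-5-(2-hydroxyethyl)-5-methyl-3-[(2R,5E,9E)-2-methyl-10-phenyldeca-5,9-dien-1-yl]-1,2-dioxolan-3-ol (C3 epimers, not isolated) | C[C@H](CC/C=C/CC/C=C/c1ccccc1)CC1(O)C[C@@](C)(CCO)OO1 | intermediate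
20 | (1R,5R)-5-methyl-1-[(2R,5E,9E)-2-methyl-10-phenyldeca-5,9-dien-1-yl]-2,6,7-trioxabicyclo[3.2.1]octane | C[C@H](CC/C=C/CC/C=C/c1ccccc1)C[C@@]12C[C@@](C)(CCO1)OO2 | intermediate
21 | dimethylaluminium 2-[(3R,5R)-3,5-dimethyl-5-[(2R,5E,9E)-2-methyl-10-phenyldeca-5,9-dien-1-yl]-1,2-dioxolan-3-yl]ethan-1-olate (not isolated) | C[C@H](CC/C=C/CC/C=C/c1ccccc1)C[C@]1(C)C[C@@](C)(CCO[Al](C)C)OO1 | intermediate
22 | 2-[(3R,5R)-3,5-dimethyl-5-[(2R,5E,9E)-2-methyl-10-phenyldeca-5,9-dien-1-yl]-1,2-dioxolan-3-yl]ethan-1-ol | C[C@H](CC/C=C/CC/C=C/c1ccccc1)C[C@]1(C)C[C@@](C)(CCO)OO1 | intermediate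
23 | 2-[(3S,5R)-3,5-dimethyl-5-[(2R,5E,9E)-2-methyl-10-phenyldeca-5,9-dien-1-yl]-1,2-dioxolan-3-yl]acetaldehyde (not isolated) | C[C@H](CC/C=C/CC/C=C/c1ccccc1)C[C@]1(C)C[C@@](C)(CC=O)OO1 | intermediate
24 | 2-[(3S,5R)-3,5-dimethyl-5-[(2R,5E,9E)-2-methyl-10-phenyldeca-5,9-dien-1-yl]-1,2-dioxolan-3-yl]acetic acid | C[C@H](CC/C=C/CC/C=C/c1ccccc1)C[C@]1(C)C[C@@](C)(CC(=O)O)OO1 | target

**Step count and risks**

Total steps: 10. Longest linear sequence: 8 steps (steps 3 to 10, from 5); steps 1 and 2 are a two-step branch that joins at step 7.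

Steps most likely to fail:

Step 9 (methyl delivery). AlMe3 may reduce the O–O bond, the ketal may ionise with loss of the peroxide oxygen instead of the ether oxygen, or methyl may attack from the open face and give the C5 epimer. The fallback sets out from ketone 17. MeMgBr with CeCl3 at −78 °C adds to the ketone without touching the oxetane and gives the tertiary alcohol F1 as both C5 epimers. Ethereal H2O2 with Me3SiOTf then opens the oxetane with inversion to the hydroperoxy diol F2. BF3·OEt2 ionises the tertiary alcohol and the hydroperoxide closes the dioxolane in an SN1 ring closure, the way 1,3-ditertiary diols give 1,2-dioxolanes with H2O2 and acid. This gives 22 together with the C5 epimer F3, which is removed by chromatography, and the route is rejoined at 22; C5 is then no longer controlled and about half the material is lost.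

Step 8 (perhydrolysis and ketal closure). The β-oxetanyl ketone may instead eliminate to an enone through its enol, form tetraoxanes, or open the oxetane with partial loss of stereospecificity. The fallback sets out from 17 and masks the ketone first. HC(OMe)3, MeOH and pyridinium p-toluenesulfonate give the dimethyl ketal F4, which cannot enolise. H2O2 with Me3SiOTf opens the oxetane intermolecularly with inversion to the hydroperoxy ketal F5. Camphorsulfonic acid then exchanges both methoxy groups for the internal OOH and OH (transketalisation), rejoining the route at 20.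

Step 4 (key alkylation and ring expansion). The carbanion may displace the tosylate directly (which gives the C3-epimeric epoxide), alkylate twice, or the ring expansion may stall in the telescoped flask. The fallback sets out from 6 and uses an electrophile with a single reactive site. Lithiated 6 opens the silyl glycidyl ether F6 (made from (S)-2-methylglycidol and t-BuMe2SiCl) to the tertiary alcohol F7. Bu4NF gives the diol F8, and TsCl with Et3N gives the primary monotosylate F9. NaH closes the epoxide 10, which is now isolated and ring-expanded in a separate flask (Me3S(O)I, KOtBu, t-BuOH, 55 °C), rejoining the route at 12.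

**Further compounds**

F1 | step 9 | (2RS,4R,7E,11E)-2,4-dimethyl-1-[(2S)-2-methyloxetan-2-yl]-12-phenyldodeca-7,11-dien-2-ol | C[C@H](CC/C=C/CC/C=C/c1ccccc1)CC(C)(O)C[C@]1(C)CCO1
F2 | step 9 | (3R,5RS,7R,10E,14E)-3-hydroperoxy-3,5,7-trimethyl-15-phenylpentadeca-10,14-diene-1,5-diol | C[C@H](CC/C=C/CC/C=C/c1ccccc1)CC(C)(O)C[C@@](C)(CCO)OO
F3 | step 9 | 2-[(3R,5S)-3,5-dimethyl-5-[(2R,5E,9E)-2-methyl-10-phenyldeca-5,9-dien-1-yl]-1,2-dioxolan-3-yl]ethan-1-ol | C[C@H](CC/C=C/CC/C=C/c1ccccc1)C[C@@]1(C)C[C@@](C)(CCO)OO1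
F4 | step 8 | (2S)-2-[(4R,7E,11E)-2,2-dimethoxy-4-methyl-12-phenyldodeca-7,11-dien-1-yl]-2-methyloxetane | C[C@H](CC/C=C/CC/C=C/c1ccccc1)CC(OC)(OC)C[C@]1(C)CCO1
F5 | step 8 | (3R,7R,10E,14E)-3-hydroperoxy-5,5-dimethoxy-3,7-dimethyl-15-phenylpentadeca-10,14-dien-1-ol | C[C@H](CC/C=C/CC/C=C/c1ccccc1)CC(OC)(OC)C[C@@](C)(CCO)OO
F6 | step 4 | tert-butyl(dimethyl){[(2R)-2-methyloxiran-2-yl]methoxy}silane | CC(C)(C)[Si](C)(C)OC[C@@]1(C)CO1
F7 | step 4 | (2R)-1-{[tert-butyl(dimethyl)silyl]oxy}-3-{2-[(2R)-2,6-dimethylhept-5-en-1-yl]-1,3-dithian-2-yl}-2-methylpropan-2-ol | C[C@H](CCC=C(C)C)CC1(C[C@@](C)(O)CO[Si](C)(C)C(C)(C)C)SCCCS1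
F8 | step 4 | (2R)-3-{2-[(2R)-2,6-dimethylhept-5-en-1-yl]-1,3-dithian-2-yl}-2-methylpropane-1,2-diol | C[C@H](CCC=C(C)C)CC1(C[C@@](C)(O)CO)SCCCS1
F9 | step 4 | (2R)-3-{2-[(2R)-2,6-dimethylhept-5-en-1-yl]-1,3-dithian-2-yl}-2-hydroxy-2-methylpropyl 4-methylbenzenesulfonate | C[C@H](CCC=C(C)C)CC1(C[C@@](C)(O)COS(=O)(=O)c2ccc(C)cc2)SCCCS1
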